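## Structural features

The target is a germacranolide: a ten-membered carbocycle (C1–C10) trans-fused across C6–C7 to an α-methylene-γ-butyrolactone (ring oxygen on C6, C11 on C7, C12 carbonyl, C13 exocyclic methylene). The carbocycle contains one Z-trisubstituted alkene, C4=C5 (methyl C15 on C4), flanked by the allylic C3 carbinol and the allylic C6 lactone oxygen; C1 and C8 are methylenes and C10 is a saturated, methyl-bearing centre. The six stereocentres form three neighbouring pairs: C2/C3 (cis-diol, 2S,3R), C6/C7 (trans lactone, 6R,7S) and C9/C10 (angelate cis to the methyl, 9S,10R). The fragile groups are the α-methylene lactone (Michael acceptor, base-sensitive), the angelate (Z to E isomerisation to the tiglate, acyl migration), the allylic diol, and any C9 ketone precursor, in which C10 can epimerise. The real difficulty is a ten-membered ring that holds a Z alkene, with stereocentres to be set on a conformationally mobile ring where small-ring rules of 1,2-induction do not apply. The feature exploited is that joining C3 to C8 turns C3–C8, C15 and C11–C13 into the six-membered ring of (S)-carvone (C3 ketone, C4=C5 ring alkene, 7S centre). C1=C2–C3–C8–C9=C10 is then a 1,5-diene whose [3,3] shift opens the six-membered ring into the ten-membered one.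

## Logic of the disconnections

35 to 32: the lactone acyl–oxygen bond (C12–O6) is cut and C12 is lowered to the alcohol level. The α-methylene lactone is the most fragile group and is made last. The gain is a precursor that carries only hydroxyls and the ester. The demand is an oxidant that takes the primary allylic C12 alcohol in the presence of three secondary ones.

32 to 31 to 28 + 29: four O–Si bonds and the C9–O acyl bond are cut. This reduces the problem to one free alcohol in a fully silylated ring. The demand is esterification of a hindered alcohol without Z/E isomerisation, and desilylation without acyl migration.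

28 to 27 to 26: the C9–H bond and then the C8–H bond are cut, so C9 becomes the enol ether carbon. This leads back to the direct product type of the ring expansion. The demand is a face-selective reduction next to C10 and an enol ether hydrolysis that does not epimerise C10.

26 to 25 to 24 to 22: the O–Si bonds at O2/O3, the C3–H bond and the C2–O bond are cut. The diol becomes a C3 enone. The demand is α′-selective enolate formation, face-selective oxygenation at C2 and chelation-controlled reduction at C3.

22 to 19 (key): C1–C10 is cut and C3–C8 is rejoined. This exchanges the ten-membered ring for a cyclohexenol with all large groups equatorial and removes the C10 centre. The demand is the trans relation of the two alkenyl groups, the E enol ether and a chair transition state.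

19 to 18 to 16 to 15: the enol O–CH2 bond and the O3–Si bond are cut. The enol ether becomes an ethyl ketone. The demand is regioselective C10 deprotonation to the E(O) enolate, O-alkylation, and a masked O3 so that the β-hydroxy ketone does not undergo retro-aldol cleavage.

15 to 14 to 12 + 13: the C9 oxidation level is adjusted and the C2–C3 bond is cut. The gain is the loss of the vinyl group and of the C3 centre. The demand is 1,2-addition to the C3 ketone on the face opposite the C8 substituent.

12 to 9 + 10: the C8–C9 bond is cut. C9, C10 and C14 come from a three-carbon aldehyde. The demand is kinetic α′-enolate formation and addition anti to the C7 side chain.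

9 to 8 to 7 to 5: the O6–Si bond and the C6–O bond are cut. Placing this oxygen on the six-membered ring removes a late allylic oxidation of the macrocycle and lets C7 control C6. The demand is γ- and not α′-enolisation, and γ-attack of the oxidant anti to C7.

5 to 4 to 2 to 1: the O12–Si bond and the C12–O bond are cut (C12–Cl in 2). Oxidising this methyl at the outset removes the late, poorly selective oxidation of an isopropenyl group beside a trisubstituted alkene. The demand is chlorination of the 1,1-disubstituted alkene only.

## Other disconnections considered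

Alternative 1: The cut is at C5–C6 and at the lactone O–C12 bond, which leads to the acyclic Z-alkenyl iodide aldehyde A1 (C5 iodide, C6 aldehyde, C12 methyl ester, angelate and acetonide in place).
- Forward step: NiCl2/CrCl2 would turn the C5–I bond into an alkenylchromium that adds to C6; the C6 alkoxide would then acylate on the C12 ester to give A2, one acetonide hydrolysis from the target.
- In its favour: C2, C3, C9 and C10 would be set in open-chain fragments by reagent-controlled reactions, which is better than the ring-derived control the chosen plan needs for C2, C3 and C9. The Z geometry is carried in the iodide, which is equal to the ring-locked Z alkene of carvone. The endgame after ring formation is one step against eight, which is clearly better.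
- Against it here: a ten-membered ring would have to be closed by C–C bond formation under high dilution with excess chromium reagent. The C6 configuration (and so the trans lactone) would be decided only in that closure. In A1, C7–H is α to the aldehyde and γ to the acrylate, so epimerisation and conjugation threaten before cyclisation.
- Comparison: the chosen plan forms the ring by a unimolecular pericyclic ring expansion that needs no dilution and fixes C10 in the same event. Its linear length is probably similar to the longest linear sequence to A1, but it is not convergent.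

Alternative 2: The cut reconnects C4 to C9, which leads to the cis-decalin mesylate A3 (C9 tertiary alcohol, C5 mesylate, lactone and acetonide in place).
- Forward step: the C9 alkoxide fragments with the C4–C9 and C5–O bonds antiperiplanar, to give the ten-membered C9 ketone A4.
- In its favour: the ring arises by fragmentation without dilution, which is equal to the chosen plan. The alkene geometry is dictated by the σ-framework, which is equal or better. C2, C3, C6 and C7 would be set on rigid chairs, which is better than macrocyclic control. The C9 ketone is delivered directly.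
- Against it here: A3 needs eight stereocentres, among them a quaternary C4 and a tertiary C9 carbinol, and three of them (C4, C5, C9) are destroyed. The C9 alkoxide can attack the lactone carbonyl through a six-membered ring. C10 becomes epimerisable under the basic conditions. α-Methylenation, C9 reduction, angeloylation and deprotection still follow.
- Comparison: the C9 reduction problem is the same in both plans, so the plans are equal on that point. The chosen plan reaches its rearrangement substrate from a terpene in twelve steps, whereas A3 would probably need many more, so the chosen plan is the better on step economy.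

Alternative 3: The cut is at C6–C7 with O6 rejoined to C13, which leads to the thirteen-membered bis-allylic ether A5.
- Forward step: deprotonation at C6 and a [2,3]-Wittig shift would form C6–C7, break O–C13 and give A6 with the C11=C13 methylene and the free C6 hydroxyl.
- In its favour: one step makes a C–C bond, two stereocentres and the exocyclic methylene, which is better than the single centre set by the chosen key step. O6 and O12 need no C–H oxidation, which is equal to the chosen plan as designed here. A thirteen-membered ether is easier to close than a ten-membered carbocycle. C2, C3, C9 and C10 come from acyclic, reagent-controlled chemistry, which is better.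
- Against it here: C6–H and C13–H are both allylic and α to oxygen, so the site of deprotonation is uncertain. The C6/C7 relation and its sense relative to the remote centres rest on a macrocyclic transition state. The allyl anion at C6 can scramble the Z C4=C5 geometry, which the carvone ring cannot. A [1,2] shift competes.
- Comparison: A6 needs about five more steps against eight in the chosen plan, so the alternative is better after the key step. The chosen plan is the safer on alkene geometry and on regiochemistry of the key event.

Key step: step 13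

## Assumptions and conventions

- Germacrane numbering of the target is used for every intermediate. β means the face of the C7 side chain and α the opposite face.
- Re-derivation of the descriptors shows that the stereocentre of (S)-carvone becomes 7S, and that the trans-dialkenyl carbinol with the E enol ether gives 10R through the chair, with a ring-trans C8=C9 bond. The precursor and product of the key step are therefore used with unchanged skeleton and stereochemistry; they carry two added spectator groups, silyloxy at C6 and at C12.
- 12 and 14 are carried as mixtures of C9 epimers (this centre is oxidised in step 9); 34 is a mixture of anomers.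

## Route

Step 1
Reactants: 1 (S)-carvone
Product: 2 (S)-10-chlorocarvone (5S)-5-(3-chloroprop-1-en-2-yl)-2-methylcyclohex-2-en-1-one
Conditions: Ca(OCl)2, CO2 (s), CH2Cl2/H2O, 0 °C
Reagents that add atoms: calcium hypochlorite, [Ca+2].[O-]Cl.[O-]Cl
Why: Ene-type allylic chlorination by HOCl formed in the flask attacks only the electron-rich 1,1-disubstituted alkene (the enone alkene is deactivated) and puts chlorine on the carbon that becomes C12; the C7 centre is not touched.

Step 2
Reactants: 2 (S)-10-chlorocarvone
Product: 4 (S)-10-hydroxycarvone, via 10-acetoxycarvone 3 (not isolated)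
Conditions: KOAc, Bu4NI (cat.), DMF, 60 °C; then K2CO3, MeOH, rt
Reagents that add atoms: potassium acetate, CC(=O)[O-].[K+]
Why: SN2 displacement of the allylic chloride by acetate (iodide catalysis, Finkelstein-type) followed by methanolysis in the same flask gives the primary allylic alcohol; mild carbonate leaves the enone alone.

Step 3
Reactants: 4 (S)-10-hydroxycarvone
Product: 5 (S)-10-(tert-butyldimethylsilyloxy)carvone
Conditions: TBSCl, imidazole, DMF, 0 °C to rt
Reagents that add atoms: tert-butyldimethylsilyl chloride, CC(C)(C)[Si](C)(C)Cl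
Why: Standard silylation of a primary alcohol; the ether prevents alkoxide conjugate addition to the enone in step 4 and is stable to all later basic steps.

Step 4
Reactants: 5 (S)-10-(tert-butyldimethylsilyloxy)carvone
Product: 7 linear bis-silyl dienol ether 1-(TBSO)-2-methyl-5-[3-(TBSO)prop-1-en-2-yl]cyclohexa-1,3-diene, via potassium dienolate 6 (not isolated)
Conditions: KOt-Bu, THF, 0 °C; then TBSCl, 0 °C
Reagents that add atoms: tert-butyldimethylsilyl chloride, CC(C)(C)[Si](C)(C)Cl
Why: Under equilibrating alkoxide conditions 2-cyclohexenones give the linearly conjugated dienolate by γ-deprotonation (here at C6) and not the kinetic α′ enolate, and the potassium dienolate is silylated on oxygen; the reaction type is thermodynamic dienolate formation with O-silylation.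

Step 5
Reactants: 7 linear bis-silyl dienol ether
Product: 8 γ-hydroxy enone (4R,5S)-5-[3-(TBSO)prop-1-en-2-yl]-4-hydroxy-2-methylcyclohex-2-en-1-one
Conditions: mCPBA, NaHCO3, CH2Cl2, −20 °C; aq Na2S2O3
Reagents that add atoms: 3-chloroperbenzoic acid, OOC(=O)c1cccc(Cl)c1
Why: Vinylogous Rubottom oxidation: the peracid attacks the γ terminus C6 of the dienol ether (the α carbon C4 is fully substituted) on the face opposite the adjacent C7 side chain, and collapse returns the enone with the 6α hydroxyl (6R, trans to C7); the dienol ether is far more nucleophilic than the 1,1-disubstituted alkene bearing an allylic ether.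

Step 6
Reactants: 8 γ-hydroxy enone
Product: 9 bis-silyl enone (4R,5S)-4-(TBSO)-5-[3-(TBSO)prop-1-en-2-yl]-2-methylcyclohex-2-en-1-one
Conditions: TBSCl, imidazole, DMAP (cat.), DMF, rt
Reagents that add atoms: tert-butyldimethylsilyl chloride, CC(C)(C)[Si](C)(C)Cl
Why: Neutral silylation of the secondary allylic alcohol stops dehydration of the γ-hydroxy enone to a phenol and gives a group inert to enolates, organometallics and hydrides.

Step 7
Reactants: 9 bis-silyl enone; 10 propanal
Product: 12 aldol (4R,5S,6S)-4-(TBSO)-5-[3-(TBSO)prop-1-en-2-yl]-6-(1-hydroxypropyl)-2-methylcyclohex-2-en-1-one, via lithium enolate 11 (not isolated)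
Conditions: LiN(i-Pr)2, THF, −78 °C; then 10, −78 °C; aq NH4Cl
Reagents that add atoms: none
Why: Kinetic deprotonation occurs at the α′ methylene C8, and the aldol addition to propanal takes place anti to the neighbouring C7 side chain, which gives the 7,8-trans product; the C9 carbinol mixture is removed in step 9.

Step 8
Reactants: 12 aldol; 13 vinylmagnesium bromide
Product: 14 diol 3β-vinyl-3α-hydroxy carbinol with the 8α-(1-hydroxypropyl) group
Conditions: 13 (3.5 equiv), CeCl3 (anhydrous), THF, −78 °C; aq NH4Cl
Reagents that add atoms: none
Why: Organocerium 1,2-addition to the C3 ketone (the first equivalent deprotonates the C9 hydroxyl; cerium suppresses enolisation and retro-aldol) in the half-chair with the C6, C7 and C8 groups pseudo-equatorial; approach anti to the adjacent C8 substituent places the vinyl group trans to it.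

Step 9
Reactants: 14 diol
Product: 15 β-hydroxy ethyl ketone (C9 ketone with free 3α-OH)
Conditions: Dess–Martin periodinane, NaHCO3, CH2Cl2, 0 °C to rt
Reagents that add atoms: none
Why: Dess–Martin oxidation of the only secondary alcohol; the tertiary bis-allylic alcohol cannot be oxidised, and buffered chromium-free conditions avoid its allylic transposition or ionisation.

Step 10
Reactants: 15 β-hydroxy ethyl ketone
Product: 16 3-O-trimethylsilyl ethyl ketone
Conditions: N-(trimethylsilyl)imidazole, CH2Cl2, rt
Reagents that add atoms: N-(trimethylsilyl)imidazole, C[Si](C)(C)n1ccnc1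
Why: Neutral silylation of the hindered tertiary alcohol; O3 must be capped because the tertiary alkoxide of this β-hydroxy ketone would undergo retro-aldol cleavage or be alkylated in step 11.

Step 11
Reactants: 16 3-O-trimethylsilyl ethyl ketone
Product: 18 (E)-methoxymethyl enol ether (C10 methyl cis to C8) with 3-O-trimethylsilyl group, via lithium E(O)-enolate 17 (not isolated)
Conditions: lithium 2,2,6,6-tetramethylpiperidide, LiBr, THF, −78 °C; then MOMCl, HMPA, −78 to −30 °C
Reagents that add atoms: chloromethyl methyl ether, COCCl
Why: Kinetic deprotonation at the unhindered C10 methylene (C8–H is shielded) with the amide–LiBr system, which favours E(O) enolates of ethyl ketones, puts the C10 methyl cis to C8; the hard electrophile MOMCl in HMPA alkylates the enolate on oxygen with retention of geometry.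

Step 12
Reactants: 18 silylated enol ether
Product: 19 rearrangement precursor 3β-vinyl-3α-hydroxy-6α-(TBSO)-7β-[3-(TBSO)prop-1-en-2-yl]-8α-[(E)-1-(methoxymethoxy)prop-1-enyl]-4-methylcyclohex-4-ene (germacrane locants)
Conditions: K2CO3, MeOH, rt
Reagents that add atoms: none
Why: Carbonate methanolysis cleaves only the trimethylsilyl ether; the tert-butyldimethylsilyl ethers and the base-stable enol ether remain.

Step 13
Reactants: 19 rearrangement precursor
Product: 22 ten-membered enone (6R,7S,10R)-6-(TBSO)-7-[3-(TBSO)prop-1-en-2-yl]-9-(methoxymethoxy)germacra-4Z,8-dien-3-one, via potassium alkoxide 20 (not isolated), via potassium enolate 21 (not isolated)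
Conditions: KH, 18-crown-6, THF, 0 °C to rt; then aq NH4Cl, −78 °C
Reagents that add atoms: none
Why: KH with the crown ether gives the dissociated alkoxide 20, whose oxyanion weakens the C3–C8 bond. A [3,3]-sigmatropic shift across C1=C2–C3–C8–C9=C10 then forms C1–C10 and breaks C3–C8; the closest known reaction type is the anionic oxy-Cope ring expansion of trans-1,2-dialkenylcyclohexanols to cyclodec-5-enones. The ten-membered ring is not closed end to end but arises by four-atom expansion of the six-membered ring through a six-membered chair transition state. In the half-chair of 20 the C6, C7 and C8 groups and the C3 vinyl group are all pseudo-equatorial, so the two alkenyl groups are gauche and reach the chair with C4 and C7 equatorial and O3 and H8 axial. The new C10 centre is controlled by the enol ether geometry: the methyl cis to C8 is pseudo-axial, bonding is suprafacial on the face that C3 leaves, and 10R results together with a ring-trans C8=C9 bond. The step needs chair over boat (the boat would give 10S) and vinyl over ring-alkene participation; the all-equatorial trans arrangement fixed by C7 secures both, the axial methyl being the only penalty. Quenching protonates the cross-conjugated Z(O) enolate 21 at C2, and the Z C4=C5 alkene, C6 and C7 are untouched.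

Step 14
Reactants: 22 ten-membered enone
Product: 24 (2S)-2-hydroxy enone, via sodium enolate 23 (not isolated)
Conditions: NaN(SiMe3)2, THF, −78 °C; then (+)-(camphorsulfonyl)oxaziridine, −78 °C; aq NH4Cl
Reagents that add atoms: (+)-(2R,8aS)-(camphorsulfonyl)oxaziridine, CC1(C)[C@@H]2CC[C@]13CS(=O)(=O)N4O[C@@]34C2
Why: Kinetic α′ deprotonation at C2 gives the Z(O) enolate, which is hydroxylated by the N-sulfonyloxaziridine (enolate oxidation); the (+)-reagent is chosen because its established sense with Z(O) ketone enolates corresponds to 2S, and the neutral enol ether and alkenes are inert to it.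

Step 15
Reactants: 24 (2S)-2-hydroxy enone
Product: 25 (2S,3R)-2,3-cis-diol
Conditions: Zn(BH4)2, Et2O, −30 to 0 °C; aq NH4Cl
Reagents that add atoms: none
Why: Chelation-controlled 1,2-reduction: zinc bridges the C2 hydroxyl and the C3 carbonyl and hydride arrives from the side of H2, which gives the erythro (ring-cis) diol and hence 3R from 2S.

Step 16
Reactants: 25 (2S,3R)-2,3-cis-diol
Product: 26 tetrakis-silyl enol ether (2,3,6,12-tetra-O-TBS)
Conditions: TBSOTf, 2,6-lutidine, CH2Cl2, −78 to 0 °C
Reagents that add atoms: tert-butyldimethylsilyl trifluoromethanesulfonate, CC(C)(C)[Si](C)(C)OS(=O)(=O)C(F)(F)F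
Why: Silylation of both secondary hydroxyls under basic conditions; protecting the diol before the C9 ketone is unmasked prevents transannular ketal formation from O2/O3 to C9, and the groups match those on O6 and O12 for one final deprotection.

Step 17
Reactants: 26 tetrakis-silyl enol ether
Product: 27 C9 ketone (2S,3R,6R,7S,10R)-2,3,6,12-tetrakis(TBSO)germacra-4Z,11(13)-dien-9-one
Conditions: oxalic acid, THF/H2O, 0 °C to rt
Reagents that add atoms: water, O
Why: Mild acid hydrolysis of the enol ether (protonation at C8, loss of the methoxymethyl unit as formaldehyde and methanol) reveals the C9 ketone and the C8 methylene while the silyl ethers survive; conditions are kept mild and short because C10 is now α to a ketone.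

Step 18
Reactants: 27 C9 ketone
Product: 28 (9S)-alcohol
Conditions: (R)-2-methyl-CBS-oxazaborolidine (cat.), catecholborane, toluene, −78 °C
Reagents that add atoms: none
Why: Corey–Bakshi–Shibata reduction: with the α-branched C10 side as the large group and the C8 methylene side as the small one, the (R)-catalyst delivers hydride to give 9S (9β-OH, cis to the C10 methyl); catecholborane at low temperature does not hydroborate the alkenes.

Step 19
Reactants: 28 (9S)-alcohol; 29 angelic acid
Product: 31 9-O-angelate, via mixed anhydride 30 (not isolated)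
Conditions: 29, 2,4,6-trichlorobenzoyl chloride, Et3N, toluene, rt; then 28, 75 °C
Reagents that add atoms: none
Why: Yamaguchi-type esterification through the mixed anhydride without a nucleophilic amine catalyst acylates the hindered alcohol and avoids the conjugate addition–elimination path that turns angelate into tiglate.

Step 20
Reactants: 31 9-O-angelate
Product: 32 tetraol angelate (2,3,6,12-tetrahydroxy)
Conditions: HF·pyridine, pyridine, THF, 0 °C to rt
Reagents that add atoms: none
Why: Buffered fluoride cleaves the four Si–O bonds without base, so the angelate neither migrates nor isomerises and the allylic alcohols are not ionised.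

Step 21
Reactants: 32 tetraol angelate
Product: 35 target CNP0229085.1, via C12 enal 33 (not isolated), via lactol 34 (not isolated)
Conditions: TEMPO (cat.), PhI(OAc)2, CH2Cl2, rt
Reagents that add atoms: none
Why: Oxoammonium oxidation is selective for the primary allylic C12 alcohol over the secondary ones; the enal is trapped by the neighbouring C6 hydroxyl as the five-membered lactol, which is oxidised in the same flask to the trans-fused α-methylene lactone, a known conversion of 1,4-diols into γ-lactones.

## Compound list

1 | (S)-carvone | C=C(C)[C@H]1CC=C(C)C(=O)C1 | starting material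
2 | (S)-10-chlorocarvone | C=C(CCl)[C@H]1CC=C(C)C(=O)C1 | intermediate
3 | (S)-10-acetoxycarvone (not isolated) | C=C(COC(C)=O)[C@H]1CC=C(C)C(=O)C1 | intermediate
4 | (S)-10-hydroxycarvone | C=C(CO)[C@H]1CC=C(C)C(=O)C1 | intermediate
5 | (S)-10-(tert-butyldimethylsilyloxy)carvone | C=C(CO[Si](C)(C)C(C)(C)C)[C@H]1CC=C(C)C(=O)C1 | intermediate
6 | potassium linear dienolate of 5 (not isolated) | C=C(CO[Si](C)(C)C(C)(C)C)[C@H]1C=CC(C)=C([O-])C1.[K+] | intermediate
7 | linear bis-silyl dienol ether, 1-(TBSO)-2-methyl-5-[3-(TBSO)prop-1-en-2-yl]cyclohexa-1,3-diene, ring centre as in 5 | C=C(CO[Si](C)(C)C(C)(C)C)[C@H]1C=CC(C)=C(O[Si](C)(C)C(C)(C)C)C1 | intermediate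
8 | (4R,5S)-5-[3-(TBSO)prop-1-en-2-yl]-4-hydroxy-2-methylcyclohex-2-en-1-one (6α-OH, trans to the C7 side chain) | C=C(CO[Si](C)(C)C(C)(C)C)[C@H]1[C@H](O)C=C(C)C(=O)C1 | intermediate
9 | (4R,5S)-4-(TBSO)-5-[3-(TBSO)prop-1-en-2-yl]-2-methylcyclohex-2-en-1-one | C=C(CO[Si](C)(C)C(C)(C)C)[C@H]1[C@H](O[Si](C)(C)C(C)(C)C)C=C(C)C(=O)C1 | intermediate
10 | propanal | CCC=O | starting material
11 | lithium α′-enolate of 9 (not isolated) | C=C(CO[Si](C)(C)C(C)(C)C)[C@H]1[C@H](O[Si](C)(C)C(C)(C)C)C=C(C)C([O-])=C1.[Li+] | intermediate
12 | aldol, (4R,5S,6S)-4-(TBSO)-5-[3-(TBSO)prop-1-en-2-yl]-6-(1-hydroxypropyl)-2-methylcyclohex-2-en-1-one, C9 epimers | C=C(CO[Si](C)(C)C(C)(C)C)[C@H]1[C@H](O[Si](C)(C)C(C)(C)C)C=C(C)C(=O)[C@@H]1C(O)CC | intermediate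
13 | vinylmagnesium bromide | C=C[Mg]Br | starting material
14 | diol: 3α-hydroxy-3β-vinyl carbinol, 6α-OTBS, 7β-side chain, 8α-(1-hydroxypropyl), C9 epimers | C=C(CO[Si](C)(C)C(C)(C)C)[C@H]1[C@H](O[Si](C)(C)C(C)(C)C)C=C(C)[C@@](O)(C=C)[C@@H]1C(O)CC | intermediate
15 | β-hydroxy ethyl ketone: as 14 with 8α-propanoyl | C=C(CO[Si](C)(C)C(C)(C)C)[C@H]1[C@H](O[Si](C)(C)C(C)(C)C)C=C(C)[C@@](O)(C=C)[C@@H]1C(=O)CC | intermediate
16 | 3-O-trimethylsilyl ether of 15 | C=C(CO[Si](C)(C)C(C)(C)C)[C@H]1[C@H](O[Si](C)(C)C(C)(C)C)C=C(C)[C@@](O[Si](C)(C)C)(C=C)[C@@H]1C(=O)CC | intermediate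
17 | lithium E(O)-enolate of 16, C10 methyl cis to C8 (not isolated) | C=C(CO[Si](C)(C)C(C)(C)C)[C@H]1[C@H](O[Si](C)(C)C(C)(C)C)C=C(C)[C@@](O[Si](C)(C)C)(C=C)[C@@H]1/C([O-])=C\C.[Li+] | intermediate
18 | (E)-1-(methoxymethoxy)prop-1-enyl compound with 3-O-trimethylsilyl group | C=C(CO[Si](C)(C)C(C)(C)C)[C@H]1[C@H](O[Si](C)(C)C(C)(C)C)C=C(C)[C@@](O[Si](C)(C)C)(C=C)[C@@H]1/C(OCOC)=C\C | intermediate
19 | rearrangement precursor: trans-dialkenyl cyclohexenol, 3α-OH, 3β-vinyl, 6α-OTBS, 7β-[3-(TBSO)prop-1-en-2-yl], 8α-[(E)-1-(methoxymethoxy)prop-1-enyl] | C=C(CO[Si](C)(C)C(C)(C)C)[C@H]1[C@H](O[Si](C)(C)C(C)(C)C)C=C(C)[C@@](O)(C=C)[C@@H]1/C(OCOC)=C\C | intermediate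
20 | potassium alkoxide of 19 (not isolated) | C=C(CO[Si](C)(C)C(C)(C)C)[C@H]1[C@H](O[Si](C)(C)C(C)(C)C)C=C(C)[C@@]([O-])(C=C)[C@@H]1/C(OCOC)=C\C.[K+] | intermediate
21 | potassium Z(O) C2=C3 enolate of 22 (not isolated) | CC(C)(C)[Si](C)(C)O[C@@H]1/C=C(/C)\C([O-])=C\C[C@@H](C)/C(OCOC)=C/[C@H]1C(=C)CO[Si](C)(C)C(C)(C)C.[K+] | intermediate
22 | (6R,7S,10R)-6-(TBSO)-7-[3-(TBSO)prop-1-en-2-yl]-9-(methoxymethoxy)germacra-4Z,8-dien-3-one (ring-trans C8=C9) | CC(C)(C)[Si](C)(C)O[C@@H]1/C=C(/C)C(=O)CC[C@@H](C)/C(OCOC)=C/[C@H]1C(=C)CO[Si](C)(C)C(C)(C)C | intermediate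
23 | sodium Z(O) C2=C3 enolate of 22 (not isolated) | CC(C)(C)[Si](C)(C)O[C@@H]1/C=C(/C)\C([O-])=C\C[C@@H](C)/C(OCOC)=C/[C@H]1C(=C)CO[Si](C)(C)C(C)(C)C.[Na+] | intermediate
24 | (2S)-2-hydroxy derivative of 22 | CC(C)(C)[Si](C)(C)O[C@@H]1/C=C(/C)C(=O)[C@@H](O)C[C@@H](C)/C(OCOC)=C/[C@H]1C(=C)CO[Si](C)(C)C(C)(C)C | intermediate
25 | (2S,3R)-2,3-cis-diol | CC(C)(C)[Si](C)(C)O[C@@H]1/C=C(/C)[C@@H](O)[C@@H](O)C[C@@H](C)/C(OCOC)=C/[C@H]1C(=C)CO[Si](C)(C)C(C)(C)C | intermediate
26 | 2,3,6,12-tetrakis-O-TBS enol ether | CC(C)(C)[Si](C)(C)O[C@@H]1/C=C(/C)[C@@H](O[Si](C)(C)C(C)(C)C)[C@@H](O[Si](C)(C)C(C)(C)C)C[C@@H](C)/C(OCOC)=C/[C@H]1C(=C)CO[Si](C)(C)C(C)(C)C | intermediate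
27 | (2S,3R,6R,7S,10R)-2,3,6,12-tetrakis(TBSO)germacra-4Z,11(13)-dien-9-one | CC(C)(C)[Si](C)(C)O[C@@H]1/C=C(/C)[C@@H](O[Si](C)(C)C(C)(C)C)[C@@H](O[Si](C)(C)C(C)(C)C)C[C@@H](C)C(=O)C[C@H]1C(=C)CO[Si](C)(C)C(C)(C)C | intermediate
28 | (9S)-alcohol of 27 | CC(C)(C)[Si](C)(C)O[C@@H]1/C=C(/C)[C@@H](O[Si](C)(C)C(C)(C)C)[C@@H](O[Si](C)(C)C(C)(C)C)C[C@@H](C)[C@@H](O)C[C@H]1C(=C)CO[Si](C)(C)C(C)(C)C | intermediate
29 | angelic acid, (Z)-2-methylbut-2-enoic acid | C/C=C(/C)C(=O)O | starting material
30 | angelic 2,4,6-trichlorobenzoic anhydride (not isolated) | C/C=C(/C)C(=O)OC(=O)c1c(Cl)cc(Cl)cc1Cl | intermediate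
31 | 9-O-angelate of 28 | CC(C)(C)[Si](C)(C)O[C@@H]1/C=C(/C)[C@@H](O[Si](C)(C)C(C)(C)C)[C@@H](O[Si](C)(C)C(C)(C)C)C[C@@H](C)[C@@H](OC(=O)/C(C)=C\C)C[C@H]1C(=C)CO[Si](C)(C)C(C)(C)C | intermediate
32 | (2S,3R,6R,7S,9S,10R)-9-angeloyloxy-germacra-4Z,11(13)-diene-2,3,6,12-tetraol | O[C@@H]1/C=C(/C)[C@@H](O)[C@@H](O)C[C@@H](C)[C@@H](OC(=O)/C(C)=C\C)C[C@H]1C(=C)CO | intermediate
33 | C12 enal of 32 (not isolated) | O[C@@H]1/C=C(/C)[C@@H](O)[C@@H](O)C[C@@H](C)[C@@H](OC(=O)/C(C)=C\C)C[C@H]1C(=C)C=O | intermediate
34 | 12,6-lactol, anomers (not isolated) | C=C1C(O)O[C@@H]2/C=C(/C)[C@@H](O)[C@@H](O)C[C@@H](C)[C@@H](OC(=O)/C(C)=C\C)C[C@@H]12 | intermediate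
35 | CNP0229085.1, (2S,3R,6R,7S,9S,10R)-9-angeloyloxy-2,3-dihydroxygermacra-4Z,11(13)-dien-12,6-olide | C=C1C(=O)O[C@@H]2/C=C(/C)[C@@H](O)[C@@H](O)C[C@@H](C)[C@@H](OC(=O)/C(C)=C\C)C[C@@H]12 | target

## Step count and least certain steps

Total: 21 steps. Longest linear sequence: 21 steps from 1; the route is linear, and 10, 13 and 29 are commercial.

Step 13 (key step). The shift may pass partly through the boat, or through the ring alkene, because the pseudo-axial C10 methyl destabilises the chair; this would erode the configuration at C10. The alkoxide or the enolate may also degrade under the strongly basic conditions before the quench. Fallback: set out from 18 and run the neutral siloxy-Cope rearrangement (degassed toluene, about 200 °C, base-washed glass), with no alkoxide and no counter-ion. This gives the trimethylsilyl dienol ether F1, which K2CO3/MeOH converts into 22.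

Step 4 (with step 5). Enolisation may lose regiocontrol, so that the cross-conjugated α′ dienolate is silylated, or the peracid may attack at the α carbon; either way the oxygen ends at the wrong carbon. Fallback: introduce O6 by allylic C–H oxidation once C3 is quaternary. Set out from 5 and apply the conditions of steps 7 to 10:
- aldol to the 6-deoxy aldol F2;
- vinyl addition to the 6-deoxy diol F3;
- oxidation to the 6-deoxy hydroxy ketone F4;
- silylation to the 6-deoxy trimethylsilyl ketone F5.

Allylic oxidation of F5 (CrO3·3,5-dimethylpyrazole, or t-BuOOH with Rh2(cap)4) at C6, the only allylic methylene of the ring alkene, gives the C6 enone F6. Luche reduction (NaBH4, CeCl3; axial hydride, conjugated ketone reduced before the hindered C9 ketone) gives the 6α-alcohol F7. TBSCl/imidazole returns the material to the route at 16.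

Step 8. Facial selectivity may be poor, because the metal aldolate chelated to the C3 carbonyl changes the shape of the C8 substituent, or the aldolate may revert by retro-aldol. Fallback: remove the free hydroxyl from the event. Set out from 12 and silylate (TMSCl, imidazole) to the trimethylsilyl ether F8. Add the vinylcerium reagent to the now bulkier, non-chelating ketone to give the carbinol F9. K2CO3/MeOH comes back at 14.

Step 11. The Z(O) enolate (methyl trans to C8) may form because of allylic strain between the C10 methyl and the hindered C8 substituent; through the chair it would lead to the 10S epimer. C-alkylation is a second risk. Fallback: set out from 15 and replace steps 10 and 11 by an in-flask silyl trap (lithium 2,2,6,6-tetramethylpiperidide added to 15 and excess TMSCl at −78 °C). This gives the bis-trimethylsilyl compound F10, whose E silyl enol ether can be purified. Selective cleavage of the enol silyl group with MeLi regenerates the lithium enolate with its geometry, and MOMCl/HMPA comes back at 18.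

Step 14. Facial selectivity may be poor. The enolate, in the crossed-alkene conformation in which the rearrangement delivers it, should expose the face that leads to the 2R alcohol, so the (+)-reagent may form a mismatched pair with the ring. Fallback: set out from 22 with the (−)-oxaziridine, so that reagent and ring reinforce each other, and accept the (2R)-alcohol F11. Mitsunobu inversion with 4-nitrobenzoic acid (PPh3, DIAD) gives the (2S)-4-nitrobenzoate F12, and K2CO3/MeOH at 0 °C comes back at 24.

Step 18. Facial selectivity may be poor because the two flanks of the C9 ketone are both ring carbons and the macrocycle may override the catalyst. Fallback: set out from 27 with the (S)-catalyst or a bulky hydride to the (9R)-alcohol F13. Mitsunobu esterification with 29 (PPh3, DIAD) inverts C9 and installs the ester in one step, coming back at 31 and making step 19 unnecessary.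

## Further compounds

F1 | step 13 | trimethylsilyl dienol ether of 22 | CC(C)(C)[Si](C)(C)O[C@@H]1/C=C(/C)\C(O[Si](C)(C)C)=C\C[C@@H](C)/C(OCOC)=C/[C@H]1C(=C)CO[Si](C)(C)C(C)(C)C
F2 | step 4 | 6-deoxy aldol from 5 (C9 epimers) | C=C(CO[Si](C)(C)C(C)(C)C)[C@H]1CC=C(C)C(=O)[C@@H]1C(O)CC
F3 | step 4 | 6-deoxy diol (3β-vinyl carbinol, C9 epimers) | C=C(CO[Si](C)(C)C(C)(C)C)[C@H]1CC=C(C)[C@@](O)(C=C)[C@@H]1C(O)CC
F4 | step 4 | 6-deoxy β-hydroxy ethyl ketone | C=C(CO[Si](C)(C)C(C)(C)C)[C@H]1CC=C(C)[C@@](O)(C=C)[C@@H]1C(=O)CC
F5 | step 4 | 6-deoxy 3-O-trimethylsilyl ethyl ketone | C=C(CO[Si](C)(C)C(C)(C)C)[C@H]1CC=C(C)[C@@](O[Si](C)(C)C)(C=C)[C@@H]1C(=O)CC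
F6 | step 4 | C6 enone of F5 | C=C(CO[Si](C)(C)C(C)(C)C)[C@H]1C(=O)C=C(C)[C@@](O[Si](C)(C)C)(C=C)[C@@H]1C(=O)CC
F7 | step 4 | 6α-alcohol from F6 | C=C(CO[Si](C)(C)C(C)(C)C)[C@H]1[C@H](O)C=C(C)[C@@](O[Si](C)(C)C)(C=C)[C@@H]1C(=O)CC
F8 | step 8 | 9-O-trimethylsilyl ether of 12 | C=C(CO[Si](C)(C)C(C)(C)C)[C@H]1[C@H](O[Si](C)(C)C(C)(C)C)C=C(C)C(=O)[C@@H]1C(O[Si](C)(C)C)CC
F9 | step 8 | 9-O-trimethylsilyl ether of 14 | C=C(CO[Si](C)(C)C(C)(C)C)[C@H]1[C@H](O[Si](C)(C)C(C)(C)C)C=C(C)[C@@](O)(C=C)[C@@H]1C(O[Si](C)(C)C)CC
F10 | step 11 | bis-trimethylsilyl compound: 3-O-silyl ether and (E)-silyl enol ether of 15 | C=C(CO[Si](C)(C)C(C)(C)C)[C@H]1[C@H](O[Si](C)(C)C(C)(C)C)C=C(C)[C@@](O[Si](C)(C)C)(C=C)[C@@H]1/C(O[Si](C)(C)C)=C\C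
F11 | step 14 | (2R)-2-hydroxy epimer of 24 | CC(C)(C)[Si](C)(C)O[C@@H]1/C=C(/C)C(=O)[C@H](O)C[C@@H](C)/C(OCOC)=C/[C@H]1C(=C)CO[Si](C)(C)C(C)(C)C
F12 | step 14 | (2S)-4-nitrobenzoate of 24 | CC(C)(C)[Si](C)(C)O[C@@H]1/C=C(/C)C(=O)[C@@H](OC(=O)c2ccc(cc2)[N+](=O)[O-])C[C@@H](C)/C(OCOC)=C/[C@H]1C(=C)CO[Si](C)(C)C(C)(C)C
F13 | step 18 | (9R)-alcohol, C9 epimer of 28 | CC(C)(C)[Si](C)(C)O[C@@H]1/C=C(/C)[C@@H](O[Si](C)(C)C(C)(C)C)[C@@H](O[Si](C)(C)C(C)(C)C)C[C@@H](C)[C@H](O)C[C@H]1C(=C)CO[Si](C)(C)C(C)(C)C
A1 | alternative 1 | acyclic Z-alkenyl iodide aldehyde with C12 methyl ester, angelate and acetonide | I/C=C(/C)[C@H]1OC(C)(C)O[C@H]1C[C@@H](C)[C@@H](OC(=O)/C(C)=C\C)C[C@H](C=O)C(=C)C(=O)OC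
A2 | alternative 1 | 2,3-O-isopropylidene derivative of the target | C=C1C(=O)O[C@@H]2/C=C(/C)[C@@H](O3)[C@@H](OC3(C)C)C[C@@H](C)[C@@H](OC(=O)/C(C)=C\C)C[C@@H]12
A3 | alternative 2 | cis-decalin C9 tertiary alcohol C5 mesylate with lactone and acetonide | O=C1O[C@@H]2[C@@H](OS(C)(=O)=O)[C@@]3(C)[C@@H](O4)[C@@H](OC4(C)C)C[C@@H](C)[C@@]3(O)C[C@H]2C1
A4 | alternative 2 | ten-membered C9 ketone with Z C4=C5 alkene, lactone and acetonide | O=C1O[C@@H]2/C=C(/C)[C@@H](O3)[C@@H](OC3(C)C)C[C@@H](C)C(=O)C[C@H]2C1
A5 | alternative 3 | thirteen-membered C6–O–C13 bis-allylic ether (C8 trans to C13 on the C7=C11 alkene) | O1C/C=C(/C)[C@@H](O2)[C@@H](OC2(C)C)C[C@@H](C)[C@@H](O[Si](C)(C)C(C)(C)C)C/C=C(\COCc2ccc(OC)cc2)C1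
A6 | alternative 3 | ten-membered C6 homoallylic alcohol with the C7 alkenyl side chain | O[C@@H]1/C=C(/C)[C@@H](O2)[C@@H](OC2(C)C)C[C@@H](C)[C@@H](O[Si](C)(C)C(C)(C)C)C[C@H]1C(=C)COCc1ccc(OC)cc1
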